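**Retrosynthetic overview**
- Target ⇐ a bicyclic 3-oxo-19-ester of the ent-labdane series: one hydride step removes the C3 oxygen and reduces the esters, then C15 is re-oxidised and C16/C19 are acetylated.
- Rings A and B are made together (ring A first, ring B second) in one oxidative radical cascade of an acyclic α-methyl β-keto ester triene (bonds C4–C5 and C10–C9, labdane numbering). Copper termination gives the 8(17)-methylidene; an 8-phenylmenthyl ester controls absolute configuration.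
- The acyclic precursor ⇐ γ-alkylation of a 2-methylacetoacetate dianion with a C16 allylic bromide (bond C1–C2).
- The bromide ⇐ geranyl bromide + methyl acetoacetate (C11–C12), E-enol triflate and hydroxymethyl Stille coupling (C13–C16), terminal allylic oxidation.

Assumption: under non-chelating conditions the (1S,2R,5S)-8-phenylmenthyl ester directs the cascade into the ent series (mirror image of the sense I recall for the (1R,2S,5R) ester in the podocarpate series); if the sense proves reversed, the enantiomeric auxiliary is used with no other change.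

Labdane numbering is used for all bicyclic compounds. The auxiliary 10 is costly but is recovered in step 11.

**Step 1**
Reactants: 1 geranyl bromide; 2 methyl acetoacetate
Product: 4 methyl (6E)-7,11-dimethyl-3-oxododeca-6,10-dienoate, via sodium lithium dianion of methyl acetoacetate 3 (not isolated)
Conditions: 2, NaH, THF, 0 °C; n-BuLi, 0 °C; then 1, 0 °C → rt; aq. HCl
Reagents that add atoms: none
Why: Weiler dianion alkylation, in which the more basic terminal carbanion displaces the allylic bromide by SN2 and leaves the E alkene untouched.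

**Step 2**
Reactants: 4 methyl (6E)-7,11-dimethyl-3-oxododeca-6,10-dienoate
Product: 5 methyl (2E,6E)-7,11-dimethyl-3-(trifluoromethylsulfonyloxy)dodeca-2,6,10-trienoate
Conditions: Tf2O, aq. Me4NOH, toluene, 5 °C
Reagents that add atoms: triflic anhydride O=S(=O)(OS(=O)(=O)C(F)(F)F)C(F)(F)F
Why: O-triflation of the β-keto ester enolate with a non-chelating tetramethylammonium counter-ion gives the E enol triflate (triflate trans to the ester), which fixes the later C12-cis-to-carboxyl geometry.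

**Step 3**
Reactants: 5 methyl (2E,6E)-7,11-dimethyl-3-(trifluoromethylsulfonyloxy)dodeca-2,6,10-trienoate
Product: 6 methyl (2E,6E)-3-(hydroxymethyl)-7,11-dimethyldodeca-2,6,10-trienoate
Conditions: Bu3SnCH2OH, Pd(PPh3)4 (5 mol %), LiCl, 1,4-dioxane, 100 °C
Reagents that add atoms: (tributylstannyl)methanol CCCC[Sn](CCCC)(CCCC)CO
Why: Stille coupling at zerovalent palladium transfers the hydroxymethyl group to the electron-poor vinyl triflate with retention of geometry, so CH2OH ends trans to the ester and cannot lactonise.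

**Step 4**
Reactants: 6 methyl (2E,6E)-3-(hydroxymethyl)-7,11-dimethyldodeca-2,6,10-trienoate
Product: 7 methyl (2E,6E)-3-[(tert-butyldiphenylsilyloxy)methyl]-7,11-dimethyldodeca-2,6,10-trienoate
Conditions: TBDPSCl, imidazole, CH2Cl2, rt
Reagents that add atoms: tert-butyl(chloro)diphenylsilane CC(C)(C)[Si](Cl)(c1ccccc1)c1ccccc1
Why: Routine silylation of the primary allylic alcohol; the TBDPS ether survives acetic acid, hydride and the later oxidations and keeps O16 distinct from O15.

**Step 5**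
Reactants: 7 methyl (2E,6E)-3-[(tert-butyldiphenylsilyloxy)methyl]-7,11-dimethyldodeca-2,6,10-trienoate
Product: 8 methyl (2E,6E,10E)-3-[(tert-butyldiphenylsilyloxy)methyl]-12-hydroxy-7,11-dimethyldodeca-2,6,10-trienoate
Conditions: SeO2 (0.2 equiv), t-BuOOH, salicylic acid (cat.), CH2Cl2, 0 °C → rt
Reagents that add atoms: tert-butyl hydroperoxide CC(C)(C)OO (terminal oxidant; the oxygen is delivered through catalytic SeO2, O=[Se]=O)
Why: Riley allylic oxidation (ene reaction then 2,3-sigmatropic shift) attacks the most electron-rich, least hindered terminal trisubstituted alkene and hydroxylates its E methyl group selectively.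

**Step 6**
Reactants: 8 methyl (2E,6E,10E)-3-[(tert-butyldiphenylsilyloxy)methyl]-12-hydroxy-7,11-dimethyldodeca-2,6,10-trienoate
Product: 9 methyl (2E,6E,10E)-12-bromo-3-[(tert-butyldiphenylsilyloxy)methyl]-7,11-dimethyldodeca-2,6,10-trienoate
Conditions: CBr4, PPh3, CH2Cl2, 0 °C
Reagents that add atoms: carbon tetrabromide BrC(Br)(Br)Br
Why: Appel bromination proceeds by SN2 on the oxyphosphonium salt under neutral conditions, without allylic transposition or loss of alkene geometry.

**Step 7**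
Reactants: 10 (1S,2R,5S)-8-phenylmenthol; 11 ethyl 2-methyl-3-oxobutanoate
Product: 12 (1S,2R,5S)-8-phenylmenthyl 2-methyl-3-oxobutanoate
Conditions: DMAP (cat.), toluene, reflux, ethanol distilled off
Reagents that add atoms: none
Why: DMAP-catalysed transesterification of a β-keto ester, driven by removal of ethanol; the α-centre is epimeric and is erased later.

**Step 8**
Reactants: 12 (1S,2R,5S)-8-phenylmenthyl 2-methyl-3-oxobutanoate; 9 methyl (2E,6E,10E)-12-bromo-3-[(tert-butyldiphenylsilyloxy)methyl]-7,11-dimethyldodeca-2,6,10-trienoate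
Product: 14 1-[(1S,2R,5S)-8-phenylmenthyl] 16-methyl (6E,10E,14E)-14-[(tert-butyldiphenylsilyloxy)methyl]-2,6,10-trimethyl-3-oxohexadeca-6,10,14-trienedioate, via sodium lithium dianion of the auxiliary keto ester 13 (not isolated)
Conditions: 12, NaH, THF, 0 °C; n-BuLi, 0 °C; then 9, −20 → 0 °C; aq. HCl
Reagents that add atoms: none
Why: Dianion γ-alkylation as in step 1 forms the C1–C2 bond; SN2 at the primary allylic bromide is far faster than attack on the hindered enoate or silyl ether.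

**Step 9** (key step)
Reactants: 14 1-[(1S,2R,5S)-8-phenylmenthyl] 16-methyl (6E,10E,14E)-14-[(tert-butyldiphenylsilyloxy)methyl]-2,6,10-trimethyl-3-oxohexadeca-6,10,14-trienedioate
Product: 15 15-methyl 19-[(1S,2R,5S)-8-phenylmenthyl] (13E)-16-(tert-butyldiphenylsilyloxy)-3-oxo-ent-labda-8(17),13-diene-15,19-dioate
Conditions: Mn(OAc)3·2H2O (2.2 equiv), Cu(OAc)2·H2O (1 equiv), degassed AcOH, rt
Reagents that add atoms: none
Why: Snider-type oxidative free-radical polyene cyclization, in which trivalent manganese generates the C4 α-keto ester radical, two 6-endo additions through chair–chair transition states close ring A then ring B as a trans-decalin with the C9 chain equatorial, the ester takes the axial site cis to the C10 methyl (podocarpate precedent), divalent copper oxidises the tertiary C8 radical to the 8(17)-methylidene faster than it can add to the hindered electron-poor enoate, and the phenyl of the auxiliary shields one face of the radical to set C4, C5, C9 and C10 absolutely (expected about 9:1; the minor diastereomer and endocyclic alkene isomers are removed by chromatography).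

**Step 10**
Reactants: 15 15-methyl 19-[(1S,2R,5S)-8-phenylmenthyl] (13E)-16-(tert-butyldiphenylsilyloxy)-3-oxo-ent-labda-8(17),13-diene-15,19-dioate
Product: 16 3-(4-methylphenylsulfonylhydrazone) of keto diester 15
Conditions: TsNHNH2, PPTS (cat.), EtOH, 70 °C
Reagents that add atoms: 4-methylbenzenesulfonohydrazide Cc1ccc(cc1)S(=O)(=O)NN
Why: Condensation at the only ketone; 3-oxo-4,4-disubstituted decalins form tosylhydrazones readily, and the hindered ester and the enoate do not react.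

**Step 11**
Reactants: 16 3-(4-methylphenylsulfonylhydrazone) of keto diester 15
Product: 17 (13E)-16-(tert-butyldiphenylsilyloxy)-ent-labda-8(17),13-diene-15,19-diol
Conditions: LiAlH4 (excess), THF, 0 °C → reflux; H2O, aq. NaOH work-up (auxiliary 10 recovered)
Reagents that add atoms: none
Why: Caglioti reduction (hydride addition to C=N, then loss of sulfinate and N2) turns C3 into CH2 while the same reagent reduces both esters to primary alcohols and releases the auxiliary; no stereocentre is touched.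

**Step 12**
Reactants: 17 (13E)-16-(tert-butyldiphenylsilyloxy)-ent-labda-8(17),13-diene-15,19-diol
Product: 18 (13E)-16-(tert-butyldiphenylsilyloxy)-19-hydroxy-ent-labda-8(17),13-dien-15-al
Conditions: MnO2 (excess), CH2Cl2, rt
Reagents that add atoms: none
Why: Activated MnO2 oxidises only the allylic C15 alcohol; the saturated neopentyl C19 alcohol is inert and the E geometry is kept.

**Step 13**
Reactants: 18 (13E)-16-(tert-butyldiphenylsilyloxy)-19-hydroxy-ent-labda-8(17),13-dien-15-al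
Product: 19 (13E)-16-(tert-butyldiphenylsilyloxy)-19-hydroxy-ent-labda-8(17),13-dien-15-oic acid
Conditions: NaClO2, NaH2PO4, 2-methyl-2-butene, t-BuOH/H2O, rt
Reagents that add atoms: sodium chlorite [Na+].[O-]Cl=O
Why: Pinnick oxidation converts the enal to the acid without isomerisation, and the alkene scavenger removes hypochlorous acid before it can attack the methylidene.

**Step 14**
Reactants: 19 (13E)-16-(tert-butyldiphenylsilyloxy)-19-hydroxy-ent-labda-8(17),13-dien-15-oic acid
Product: 22 (2E)-3-(acetoxymethyl)-5-[(1R,4aS,5R,8aS)-5-(acetoxymethyl)-5,8a-dimethyl-2-methylidenedecahydronaphthalen-1-yl]pent-2-enoic acid, via (13E)-16,19-dihydroxy-ent-labda-8(17),13-dien-15-oic acid 20 (not isolated), via acetic mixed anhydride of the diacetate acid 21 (not isolated)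
Conditions: TBAF, THF, rt; then Ac2O, pyridine, DMAP (cat.), rt; then H2O
Reagents that add atoms: acetic anhydride CC(=O)OC(C)=O
Why: Fluoride desilylation frees O16, DMAP-catalysed acetylation esterifies both primary alcohols, and the transient mixed anhydride at C15 is hydrolysed on aqueous work-up; O16 is trans to the carboxyl, so no lactone can form.

**Compound list**
1 | geranyl bromide, (2E)-1-bromo-3,7-dimethylocta-2,6-diene | CC(C)=CCC/C(C)=C/CBr | starting material
2 | methyl acetoacetate | CC(=O)CC(=O)OC | starting material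
3 | sodium lithium dianion of methyl acetoacetate | [Na+].[Li+].[CH2-]C(=O)[CH-]C(=O)OC | intermediate (not isolated)
4 | methyl (6E)-7,11-dimethyl-3-oxododeca-6,10-dienoate | COC(=O)CC(=O)CC/C=C(\C)CCC=C(C)C | intermediate
5 | methyl (2E,6E)-7,11-dimethyl-3-(trifluoromethylsulfonyloxy)dodeca-2,6,10-trienoate | COC(=O)/C=C(/OS(=O)(=O)C(F)(F)F)CC/C=C(\C)CCC=C(C)C | intermediate
6 | methyl (2E,6E)-3-(hydroxymethyl)-7,11-dimethyldodeca-2,6,10-trienoate | COC(=O)/C=C(/CO)CC/C=C(\C)CCC=C(C)C | intermediate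
7 | methyl (2E,6E)-3-[(tert-butyldiphenylsilyloxy)methyl]-7,11-dimethyldodeca-2,6,10-trienoate | COC(=O)/C=C(/CO[Si](c1ccccc1)(c1ccccc1)C(C)(C)C)CC/C=C(\C)CCC=C(C)C | intermediate
8 | methyl (2E,6E,10E)-3-[(tert-butyldiphenylsilyloxy)methyl]-12-hydroxy-7,11-dimethyldodeca-2,6,10-trienoate | COC(=O)/C=C(/CO[Si](c1ccccc1)(c1ccccc1)C(C)(C)C)CC/C=C(\C)CC/C=C(\C)CO | intermediate
9 | methyl (2E,6E,10E)-12-bromo-3-[(tert-butyldiphenylsilyloxy)methyl]-7,11-dimethyldodeca-2,6,10-trienoate | COC(=O)/C=C(/CO[Si](c1ccccc1)(c1ccccc1)C(C)(C)C)CC/C=C(\C)CC/C=C(\C)CBr | intermediate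
10 | (1S,2R,5S)-8-phenylmenthol, (1S,2R,5S)-5-methyl-2-(2-phenylpropan-2-yl)cyclohexan-1-ol | O[C@H]1C[C@@H](C)CC[C@@H]1C(C)(C)c1ccccc1 | starting material
11 | ethyl 2-methyl-3-oxobutanoate (racemic) | CCOC(=O)C(C)C(C)=O | starting material
12 | (1S,2R,5S)-8-phenylmenthyl 2-methyl-3-oxobutanoate (epimers at the α-carbon) | CC(=O)C(C)C(=O)O[C@H]1C[C@@H](C)CC[C@@H]1C(C)(C)c1ccccc1 | intermediate
13 | sodium lithium dianion of 12 | [Na+].[Li+].[CH2-]C(=O)[C-](C)C(=O)O[C@H]1C[C@@H](C)CC[C@@H]1C(C)(C)c1ccccc1 | intermediate (not isolated)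
14 | 1-[(1S,2R,5S)-8-phenylmenthyl] 16-methyl (6E,10E,14E)-14-[(tert-butyldiphenylsilyloxy)methyl]-2,6,10-trimethyl-3-oxohexadeca-6,10,14-trienedioate (C2 epimers) | COC(=O)/C=C(/CO[Si](c1ccccc1)(c1ccccc1)C(C)(C)C)CC/C=C(\C)CC/C=C(\C)CCC(=O)C(C)C(=O)O[C@H]1C[C@@H](C)CC[C@@H]1C(C)(C)c1ccccc1 | intermediate
15 | 15-methyl 19-[(1S,2R,5S)-8-phenylmenthyl] (4S,5S,9R,10S,13E)-16-(tert-butyldiphenylsilyloxy)-3-oxolabda-8(17),13-diene-15,19-dioate; ent-labdane, trans-decalin, 5-H and 9-H β, C10 methyl and C19 ester α | C=C1CC[C@@H]2[C@](C)(C(=O)O[C@H]3C[C@@H](C)CC[C@@H]3C(C)(C)c3ccccc3)C(=O)CC[C@@]2(C)[C@@H]1CC/C(=C\C(=O)OC)CO[Si](c1ccccc1)(c1ccccc1)C(C)(C)C | intermediate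
16 | 3-(4-methylphenylsulfonylhydrazone) of 15 (4S,5S,9R,10S,13E; C=N geometry not defined) | C=C1CC[C@@H]2[C@](C)(C(=O)O[C@H]3C[C@@H](C)CC[C@@H]3C(C)(C)c3ccccc3)C(=NNS(=O)(=O)c3ccc(C)cc3)CC[C@@]2(C)[C@@H]1CC/C(=C\C(=O)OC)CO[Si](c1ccccc1)(c1ccccc1)C(C)(C)C | intermediate
17 | (4R,5S,9R,10S,13E)-16-(tert-butyldiphenylsilyloxy)labda-8(17),13-diene-15,19-diol (ent-labdane) | C=C1CC[C@@H]2[C@](C)(CO)CCC[C@@]2(C)[C@@H]1CC/C(=C\CO)CO[Si](c1ccccc1)(c1ccccc1)C(C)(C)C | intermediate
18 | (4R,5S,9R,10S,13E)-16-(tert-butyldiphenylsilyloxy)-19-hydroxylabda-8(17),13-dien-15-al (ent-labdane) | C=C1CC[C@@H]2[C@](C)(CO)CCC[C@@]2(C)[C@@H]1CC/C(=C\C=O)CO[Si](c1ccccc1)(c1ccccc1)C(C)(C)C | intermediate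
19 | (4R,5S,9R,10S,13E)-16-(tert-butyldiphenylsilyloxy)-19-hydroxylabda-8(17),13-dien-15-oic acid (ent-labdane) | C=C1CC[C@@H]2[C@](C)(CO)CCC[C@@]2(C)[C@@H]1CC/C(=C\C(=O)O)CO[Si](c1ccccc1)(c1ccccc1)C(C)(C)C | intermediate
20 | (4R,5S,9R,10S,13E)-16,19-dihydroxylabda-8(17),13-dien-15-oic acid (ent-labdane) | C=C1CC[C@@H]2[C@](C)(CO)CCC[C@@]2(C)[C@@H]1CC/C(=C\C(=O)O)CO | intermediate (not isolated)
21 | acetic (4R,5S,9R,10S,13E)-16,19-diacetoxylabda-8(17),13-dien-15-oic anhydride | C=C1CC[C@@H]2[C@](C)(COC(C)=O)CCC[C@@]2(C)[C@@H]1CC/C(=C\C(=O)OC(C)=O)COC(C)=O | intermediate (not isolated)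
22 | (2E)-3-(acetoxymethyl)-5-[(1R,4aS,5R,8aS)-5-(acetoxymethyl)-5,8a-dimethyl-2-methylidenedecahydronaphthalen-1-yl]pent-2-enoic acid (16,19-diacetoxy-ent-labda-8(17),13E-dien-15-oic acid) | C=C1CC[C@@H]2[C@](C)(COC(C)=O)CCC[C@@]2(C)[C@@H]1CC/C(=C\C(=O)O)COC(C)=O | target

**Step count and risks**
Total steps: 14. Longest linear sequence: 13 (steps 1–6 and 8–14; step 7 is a one-step side branch).

Most likely to fail, step 9 (face selectivity of the auxiliary, C4 outcome, interception of the C8 radical by the side chain). The fallback sets out from 9 and comes back at 17, and builds C4 after ring closure. Methyl acetoacetate 2 is transesterified with commercial (1R,2S,5R)-8-phenylmenthol (DMAP, toluene, reflux) to (1R,2S,5R)-8-phenylmenthyl 3-oxobutanoate F1. Its dianion (NaH, n-BuLi) is alkylated with 9 to the α-unsubstituted triene keto ester F2. Mn(OAc)3·2H2O, Cu(OAc)2·H2O and Yb(OTf)3 in CF3CH2OH at −5 °C close both rings through the chelated radical, for which the (1R,2S,5R) auxiliary is the one expected to lead to the ent series, giving the enolisable bicyclic β-keto ester F3. C-Methylation (K2CO3, MeI, acetone) from the face opposite the C10 methyl gives the C4-methyl keto ester F4. Its tosylhydrazone F5 is reduced with LiAlH4 as in step 11 to give 17.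

Second, step 11 (hydride addition to a hindered hydrazone may give the 2-ene instead). The fallback sets out from 15 and comes back at 17, and deoxygenates C3 by a radical route. NaBH4 (MeOH, 0 °C) reduces only the ketone to the 3-hydroxy diester F6. 1,1'-Thiocarbonyldiimidazole with DMAP (toluene, 90 °C) gives the 3-O-imidazolylthiocarbonyl diester F7. Bu3SnH with AIBN (toluene, 110 °C, Barton–McCombie) gives the 3-deoxy diester F8. LiAlH4 (THF, 0 °C → rt) then reduces both esters to 17.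

Third, step 3 (slow transfer of the sp3 hydroxymethyl group from tin, possible E/Z leakage from step 2). The fallback sets out from 1 and comes back at 7, and makes the C13=C14 bond by olefination instead of coupling. The N,N-dimethylhydrazone of (tert-butyldiphenylsilyloxy)acetone F9 is deprotonated at its methyl group (LDA, THF, −78 °C) and alkylated with 1 to the alkylated hydrazone F10. Hydrolysis (aq. oxalic acid) gives (5E)-1-(tert-butyldiphenylsilyloxy)-6,10-dimethylundeca-5,9-dien-2-one F11. Horner–Wadsworth–Emmons reaction with trimethyl phosphonoacetate and NaH in THF gives 7 after chromatographic removal of the minor 2Z isomer.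

**Further compounds**
F1 | step 9 | (1R,2S,5R)-8-phenylmenthyl 3-oxobutanoate | CC(=O)CC(=O)O[C@@H]1C[C@H](C)CC[C@H]1C(C)(C)c1ccccc1
F2 | step 9 | 1-[(1R,2S,5R)-8-phenylmenthyl] 16-methyl (6E,10E,14E)-14-[(tert-butyldiphenylsilyloxy)methyl]-6,10-dimethyl-3-oxohexadeca-6,10,14-trienedioate | COC(=O)/C=C(/CO[Si](c1ccccc1)(c1ccccc1)C(C)(C)C)CC/C=C(\C)CC/C=C(\C)CCC(=O)CC(=O)O[C@@H]1C[C@H](C)CC[C@H]1C(C)(C)c1ccccc1
F3 | step 9 | 15-methyl 19-[(1R,2S,5R)-8-phenylmenthyl] (13E)-16-(tert-butyldiphenylsilyloxy)-3-oxo-18-nor-ent-labda-8(17),13-diene-15,19-dioate (C4 enolisable) | C=C1CC[C@@H]2C(C(=O)O[C@@H]3C[C@H](C)CC[C@H]3C(C)(C)c3ccccc3)C(=O)CC[C@@]2(C)[C@@H]1CC/C(=C\C(=O)OC)CO[Si](c1ccccc1)(c1ccccc1)C(C)(C)C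
F4 | step 9 | 15-methyl 19-[(1R,2S,5R)-8-phenylmenthyl] (13E)-16-(tert-butyldiphenylsilyloxy)-3-oxo-ent-labda-8(17),13-diene-15,19-dioate | C=C1CC[C@@H]2[C@](C)(C(=O)O[C@@H]3C[C@H](C)CC[C@H]3C(C)(C)c3ccccc3)C(=O)CC[C@@]2(C)[C@@H]1CC/C(=C\C(=O)OC)CO[Si](c1ccccc1)(c1ccccc1)C(C)(C)C
F5 | step 9 | 3-(4-methylphenylsulfonylhydrazone) of F4 | C=C1CC[C@@H]2[C@](C)(C(=O)O[C@@H]3C[C@H](C)CC[C@H]3C(C)(C)c3ccccc3)C(=NNS(=O)(=O)c3ccc(C)cc3)CC[C@@]2(C)[C@@H]1CC/C(=C\C(=O)OC)CO[Si](c1ccccc1)(c1ccccc1)C(C)(C)C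
F6 | step 11 | 15-methyl 19-[(1S,2R,5S)-8-phenylmenthyl] (13E)-16-(tert-butyldiphenylsilyloxy)-3-hydroxy-ent-labda-8(17),13-diene-15,19-dioate (C3 epimer not defined) | C=C1CC[C@@H]2[C@](C)(C(=O)O[C@H]3C[C@@H](C)CC[C@@H]3C(C)(C)c3ccccc3)C(O)CC[C@@]2(C)[C@@H]1CC/C(=C\C(=O)OC)CO[Si](c1ccccc1)(c1ccccc1)C(C)(C)C
F7 | step 11 | 3-O-(imidazol-1-ylthiocarbonyl) derivative of F6 | C=C1CC[C@@H]2[C@](C)(C(=O)O[C@H]3C[C@@H](C)CC[C@@H]3C(C)(C)c3ccccc3)C(OC(=S)n3ccnc3)CC[C@@]2(C)[C@@H]1CC/C(=C\C(=O)OC)CO[Si](c1ccccc1)(c1ccccc1)C(C)(C)C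
F8 | step 11 | 15-methyl 19-[(1S,2R,5S)-8-phenylmenthyl] (13E)-16-(tert-butyldiphenylsilyloxy)-ent-labda-8(17),13-diene-15,19-dioate | C=C1CC[C@@H]2[C@](C)(C(=O)O[C@H]3C[C@@H](C)CC[C@@H]3C(C)(C)c3ccccc3)CCC[C@@]2(C)[C@@H]1CC/C(=C\C(=O)OC)CO[Si](c1ccccc1)(c1ccccc1)C(C)(C)C
F9 | step 3 | N,N-dimethylhydrazone of (tert-butyldiphenylsilyloxy)acetone | CC(CO[Si](c1ccccc1)(c1ccccc1)C(C)(C)C)=NN(C)C
F10 | step 3 | N,N-dimethylhydrazone of (5E)-1-(tert-butyldiphenylsilyloxy)-6,10-dimethylundeca-5,9-dien-2-one | CC(C)=CCC/C(C)=C/CCC(CO[Si](c1ccccc1)(c1ccccc1)C(C)(C)C)=NN(C)C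
F11 | step 3 | (5E)-1-(tert-butyldiphenylsilyloxy)-6,10-dimethylundeca-5,9-dien-2-one | CC(C)=CCC/C(C)=C/CCC(=O)CO[Si](c1ccccc1)(c1ccccc1)C(C)(C)C
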